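Remark on the chemistry: the target has no stereocentre and no stable stereoaxis, so it is achiral; "single enantiomer" is taken to mean the compound as drawn.

## Structural features

The target is 2-(2,4-dimethoxyphenyl)-3,5,6,7,8-pentamethoxy-4H-chromen-4-one: a benzo ring A (C4a, C5–C8, C8a) fused to a γ-pyranone ring C (O1, C2, C3, C4), with ring B (2,4-dimethoxyphenyl) joined through the C2–C1' bond. Ring A is hexasubstituted and carries no hydrogen: four contiguous methoxy carbons C5–C8, the ether carbon C8a and the acyl-bearing C4a. Ring C is also fully substituted (3-OMe, 2-aryl), and the C2–C1' bond, flanked by 3-OMe and 2'-OMe, is twisted but rotates freely. Fragile points are the 5-OMe group peri to the C4 carbonyl (cleaved by Lewis acids), the pyranone C2 position (opened by hydroxide and hard nucleophiles), and the electron-rich rings A and B (sensitive to oxidants and electrophiles). The real difficulty is the pentaoxygenated ring A: no cheap benzene carries this pattern together with a handle for the pyranone, and stepwise aromatic oxygenation is long. The key step exploits the tetrad C5(O)–C6(OMe)–C7(OMe)–C8(O), which has the carbon skeleton and oxidation pattern of a squaric acid diester. Because that tetrad is locally symmetric, it can be grafted onto the C5=C6 bond of a monocyclic 2-aryl-3-methoxy-4-pyranone (the carbons that become C4a and C8a) without a regiochemical question. In one sentence: ring A is built last, by thermal ring expansion of a 4-hydroxy-2,3-dimethoxy-4-(4-oxopyranyl)cyclobutenone onto a preformed ring C that already carries ring B.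

## Logic of the disconnections

12 to 11: the two O–CH3 bonds at O5 and O8 are cut. The reason is that a 5,8-hydroquinone with 6,7-dimethoxy groups is the innate product of a squarate ring expansion. The gain is small in atoms but opens the key disconnection. The forward step must methylate a hydrogen-bonded 5-OH completely and keep oxygen away from the hydroquinone.

11 to 8 (through 10 and 9): the C4a–C5 bond is cut after retro-tautomerization, and the resulting dienylketene is folded back into a four-membered ring by reconnecting C5 to C8. The reason is that all four oxygenated carbons of ring A then sit in one small, symmetric ring. The gain is the whole of ring A: a bicyclic, hexasubstituted arene becomes a cyclobutenone hanging on a monocyclic pyranone. The forward step must open the four-membered ring with the hydroxyl rotating outward and must close the ketene onto the pyranone CH carbon faster than the hydroxyl can capture it.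

8 to 5 and 6: the C8–C8a bond (pyranone C6 to carbinol carbon) is cut. The reason is that 6 is a commercial C4 block that already holds C5–C8 with their oxygens, and 5 holds rings B and C complete. The gain is full convergence of two fragments of similar size. The forward step needs metalation of 5 at a pyranone CH without attack on the dimethoxyarene, and 1,2-addition to one carbonyl of 6.

5 to 3 and 4: the C2–C1' bond is cut. The reason is that C2 of a 3-oxygenated 4-pyranone is its natural site of halogenation, which makes 3 a vinylogous acyl bromide for cross-coupling. The gain is that ring B is reduced to a commercial boronic acid. The forward step must couple an ortho-substituted, electron-rich boronic acid without destroying the base-sensitive bromopyranone.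

3 to 2 to 1: the O–CH3 bond at O3 and the C2–Br bond are cut in turn. The reason is that the enolic hydroxyl of 1 directs the electrophile to C2 and is then capped. The gain is a commercial starting pyranone. The forward steps need regioselective monobromination and O-methylation without displacement of bromide.

## Other disconnections considered

Alternative 1: the first route that comes to mind cuts O1–C2 and C2–C3 of ring C. Forward, 1-(2-hydroxy-3,4,5,6-tetramethoxyphenyl)ethan-1-one A1 is condensed with 2,4-dimethoxybenzaldehyde A2 (Claisen–Schmidt) to the chalcone A3. Algar–Flynn–Oyamada oxidation would give the flavonol A4, and O-methylation the target. The chosen plan is preferred on structure and mechanism: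
- A1 is itself the hard part of the molecule and needs a multistep oxygenation and acylation sequence on a benzene ring.
- The 6'-methoxy group of A3 twists the enone and is expected to favour 5-exo closure to an aurone over 6-endo closure to A4.
- The ring-A problem is only moved, not solved.

Alternative 2: a three-component cut at C4–C4a, C4–C3 and O1–C2. Forward, 2-iodo-3,4,5,6-tetramethoxyphenol A5, carbon monoxide A6 and 1-ethynyl-2,4-dimethoxybenzene A7 are joined by a palladium-catalysed carbonylative Sonogashira coupling and cyclization to the 3-unsubstituted flavone A8. C3 must then be oxidized to A4 and methylated. The chosen plan is preferred on structure and step economy: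
- A5 again contains the whole pentaoxygenated ring and is not commercial.
- The ynone intermediate can close 5-exo as well as 6-endo.
- The 3-methoxy group costs two further steps on an oxidation-sensitive flavone.

Alternative 3: a like-polarity cut of the C2–C1' bond alone. Forward, 3,5,6,7,8-pentamethoxy-4H-chromen-4-one A9 and 1,3-dimethoxybenzene A10 would be joined by a palladium(II)-mediated dehydrogenative C–H/C–H coupling. The chosen plan is preferred on structure and mechanism:
- The step forms one bond and leaves the complete oxygenated chromone A9 to conventional synthesis.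
- Palladation at C2 is hindered by the adjacent 3-methoxy group.
- The arene partner offers two competing positions (C4 and C2).

Key step: step 5

## Route

Step 1
Reactants: 1 3-hydroxy-4H-pyran-4-one (pyromeconic acid)
Product: 2 2-bromo-3-hydroxy-4H-pyran-4-one
Conditions: NBS (1.05 equiv), MeCN, 0 °C to rt
Reagents that add atoms: N-bromosuccinimide (NBS), O=C1CCC(=O)N1Br
Why: Electrophilic bromination of an enol: the 3-OH makes C2 the nucleophilic β-carbon of the C2=C3 enol, the same ortho-to-hydroxyl selectivity that governs substitution of kojic acid and related 3-hydroxy-4-pyranones.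

Step 2
Reactants: 2 2-bromo-3-hydroxy-4H-pyran-4-one
Product: 3 2-bromo-3-methoxy-4H-pyran-4-one
Conditions: MeI (excess), K2CO3, acetone, 40 °C
Reagents that add atoms: iodomethane, CI
Why: Williamson O-methylation of the acidic enolic hydroxyl; the mild carbonate base and excess MeI should make alkylation faster than any displacement of the vinylogous acyl bromide.

Step 3
Reactants: 3 2-bromo-3-methoxy-4H-pyran-4-one; 4 (2,4-dimethoxyphenyl)boronic acid
Product: 5 2-(2,4-dimethoxyphenyl)-3-methoxy-4H-pyran-4-one
Conditions: Pd(OAc)2 (cat.), SPhos (cat.), K3PO4, PhMe/H2O (10:1), 80 °C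
Reagents that add atoms: none
Why: Suzuki–Miyaura coupling; the C2–Br bond of 3 is a vinylogous acyl bromide and should add oxidatively with ease, and a biaryl dialkylphosphine ligand supports transmetalation of the ortho-substituted boronic acid. Little water and a phosphate base limit protodeboronation and opening of the pyranone.

Step 4
Reactants: 5 2-(2,4-dimethoxyphenyl)-3-methoxy-4H-pyran-4-one; 6 3,4-dimethoxycyclobut-3-ene-1,2-dione (dimethyl squarate)
Product: 8 2-(2,4-dimethoxyphenyl)-6-(1-hydroxy-2,3-dimethoxy-4-oxocyclobut-2-en-1-yl)-3-methoxy-4H-pyran-4-one (racemic), via 6-chloromagnesio pyranone 7 (not isolated)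
Conditions: TMPMgCl·LiCl (1.05 equiv), THF, −40 °C; then 6, −78 to −20 °C; aq. NH4Cl
Reagents that add atoms: none
Why: Directed C–H magnesiation with a hindered amide base at C6–H, the most acidic C–H of 5 (next to the ring oxygen), gives 7, which has no β-leaving group and leaves the dimethoxyarene untouched. Then follows the standard 1,2-addition of an organometallic to one of the two equivalent carbonyls of a squarate ester. The new carbinol centre is racemic and is destroyed in step 5.

Step 5
Reactants: 8 2-(2,4-dimethoxyphenyl)-6-(1-hydroxy-2,3-dimethoxy-4-oxocyclobut-2-en-1-yl)-3-methoxy-4H-pyran-4-one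
Product: 11 2-(2,4-dimethoxyphenyl)-5,8-dihydroxy-3,6,7-trimethoxy-4H-chromen-4-one, via dienylketene 9 (not isolated), via 4aH-chromene-4,5-dione tautomer 10 (not isolated)
Conditions: PhMe (degassed), 110 °C, Ar
Reagents that add atoms: none
Why: On heating, the C(=O)–C(OH) bond of the cyclobutenone opens in a thermal 4π conrotatory electrocyclic reaction, and the donor hydroxyl rotates outward (torquoselectivity), which places the pyranonyl group cis to the ketene in 9. The ketene C=C, the central enol ether C=C and the pyranone C5=C6 bond of 9 form a (Z)-dienylketene that closes by a thermal 6π disrotatory electrocyclization, ketene carbon to pyranone C5 (the future C4a), which makes the C4a–C5 bond and the six-membered carbocycle of 10. In 10 the 4a-H lies between two carbonyl groups, so it enolizes at once to the aromatic hydroquinone 11, which makes the sequence irreversible. The closest known reaction type is the Moore–Liebeskind ring expansion of 4-alkenyl- and 4-(hetero)aryl-4-hydroxycyclobutenones derived from squarate esters, applied here to a 4-oxopyranyl substituent. No stereocentre survives, because the carbinol carbon of 8 and C4a of 10 both become sp2. The selectivity needed is ring expansion over capture of the ketene by the hydroxyl; it is secured by the outward rotation of the hydroxyl and by the ease of electrocyclization onto a weakly aromatic pyranone C=C bond. Site selectivity is fixed, since pyranone C5 is the only π-terminus within reach, and attachment of the squarate through the neighbouring pyranone carbon would lead to the same 11 because the squarate unit is symmetric. One operation thus sets C5 to C8 of ring A with all four oxygens in place.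

Step 6
Reactants: 11 2-(2,4-dimethoxyphenyl)-5,8-dihydroxy-3,6,7-trimethoxy-4H-chromen-4-one
Product: 12 2-(2,4-dimethoxyphenyl)-3,5,6,7,8-pentamethoxy-4H-chromen-4-one (target)
Conditions: Me2SO4 (excess), K2CO3, acetone, reflux, Ar
Reagents that add atoms: dimethyl sulfate, COS(=O)(=O)OC
Why: Williamson methylation of both phenols; dimethyl sulfate with carbonate in refluxing acetone is the standard way to methylate the hydrogen-bonded 5-OH of flavones, and the inert atmosphere protects the hydroquinone anion from oxidation.

## Compound list

1 | 3-hydroxy-4H-pyran-4-one (pyromeconic acid) | O=c1ccocc1O | starting material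
2 | 2-bromo-3-hydroxy-4H-pyran-4-one | O=c1ccoc(Br)c1O | intermediate
3 | 2-bromo-3-methoxy-4H-pyran-4-one | COc1c(Br)occc1=O | intermediate
4 | (2,4-dimethoxyphenyl)boronic acid | COc1ccc(B(O)O)c(OC)c1 | starting material
5 | 2-(2,4-dimethoxyphenyl)-3-methoxy-4H-pyran-4-one | COc1ccc(-c2occc(=O)c2OC)c(OC)c1 | intermediate
6 | 3,4-dimethoxycyclobut-3-ene-1,2-dione (dimethyl squarate) | COC1=C(OC)C(=O)C1=O | starting material
7 | chloro[6-(2,4-dimethoxyphenyl)-5-methoxy-4-oxo-4H-pyran-2-yl]magnesium | COc1ccc(-c2oc([Mg]Cl)cc(=O)c2OC)c(OC)c1 | intermediate
8 | 2-(2,4-dimethoxyphenyl)-6-(1-hydroxy-2,3-dimethoxy-4-oxocyclobut-2-en-1-yl)-3-methoxy-4H-pyran-4-one (racemic) | COC1=C(OC)C(O)(c2cc(=O)c(OC)c(-c3ccc(OC)cc3OC)o2)C1=O | intermediate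
9 | 2-(2,4-dimethoxyphenyl)-6-[(1Z)-1-hydroxy-2,3-dimethoxy-4-oxobuta-1,3-dien-1-yl]-3-methoxy-4H-pyran-4-one (dienylketene) | O=C=C(OC)/C(OC)=C(/O)c1cc(=O)c(OC)c(-c2ccc(OC)cc2OC)o1 | intermediate
10 | 2-(2,4-dimethoxyphenyl)-8-hydroxy-3,6,7-trimethoxy-4aH-chromene-4,5-dione (racemic, transient) | COC1=C(OC)C(=O)C2C(=O)C(OC)=C(c3ccc(OC)cc3OC)OC2=C1O | intermediate
11 | 2-(2,4-dimethoxyphenyl)-5,8-dihydroxy-3,6,7-trimethoxy-4H-chromen-4-one | COc1ccc(-c2oc3c(O)c(OC)c(OC)c(O)c3c(=O)c2OC)c(OC)c1 | intermediate
12 | 2-(2,4-dimethoxyphenyl)-3,5,6,7,8-pentamethoxy-4H-chromen-4-one | COc1ccc(-c2oc3c(OC)c(OC)c(OC)c(OC)c3c(=O)c2OC)c(OC)c1 | target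

## Step count and risk

Total step count: 6. Longest linear sequence: 6 steps (1 to 2 to 3 to 5 to 8 to 11 to 12); 4 and 6 enter as commercial materials.

Least certain steps:

Step 5 (key step). The most likely failure is ring opening with the hydroxyl turned inward, or a slow electrocyclization, followed by intramolecular capture of the ketene by the hydroxyl (lactonization). A second failure mode is oxidation of the electron-rich hydroquinone by air during isolation. The fallback removes the free hydroxyl before the ring expansion. It sets out from 8, which is O-methylated at the tertiary alcohol (MeI, Ag2O) to 2-(2,4-dimethoxyphenyl)-3-methoxy-6-(1,2,3-trimethoxy-4-oxocyclobut-2-en-1-yl)-4H-pyran-4-one F1. Thermolysis of this ether in toluene should give the oxidation-stable monophenol 2-(2,4-dimethoxyphenyl)-5-hydroxy-3,6,7,8-tetramethoxy-4H-chromen-4-one F2 by the same electrocyclic sequence, with no hydroxyl left to intercept the ketene. Methylation of the single remaining 5-OH (Me2SO4, K2CO3) returns to the route at 12.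

Step 4. The most likely failures are incomplete or unselective metalation, self-condensation of the metalated pyranone with unmetalated 5 by conjugate addition during the metalation period, and sluggish addition of the stabilized organomagnesium to the vinylogous ester carbonyl. The fallback separates carbanion formation from the amide base. It sets out from 5, which is zincated with the milder TMPZnCl·LiCl and quenched with iodine to give 2-(2,4-dimethoxyphenyl)-6-iodo-3-methoxy-4H-pyran-4-one F3. Iodine–magnesium exchange with iPrMgCl·LiCl at −78 °C then comes back to the route at 7, which is trapped with 6 at that temperature to give 8.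

Step 3. The most likely failures are protodeboronation of the electron-rich, ortho-substituted boronic acid and hydrolytic opening or substitution of the bromopyranone by the aqueous base. The fallback inverts the polarity of the coupling and avoids bromide, boron and aqueous base altogether. It sets out from 1, which is O-methylated (MeI, K2CO3) to 3-methoxy-4H-pyran-4-one F4. Zincation with TMPZnCl·LiCl at C2–H, which is flanked by the ring oxygen and the methoxy-bearing C3, gives chloro(3-methoxy-4-oxo-4H-pyran-2-yl)zinc F5. Negishi coupling of F5 with 1-iodo-2,4-dimethoxybenzene F6 (Pd catalyst, THF) comes back to the route at 5.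

Step 6. The most likely failures are incomplete methylation of the hydrogen-bonded 5-OH and oxidation of the hydroquinone dianion by traces of oxygen under basic conditions. The fallback accepts the oxidation instead of fighting it. It sets out from 11, which is oxidized deliberately (Ag2O or air) to the stable quinone 2-(2,4-dimethoxyphenyl)-3,6,7-trimethoxy-4H-chromene-4,5,8-trione F7. Reductive methylation (Na2S2O4, Me2SO4, KOH, Bu4NBr, THF/H2O), in which the hydroquinone is formed and alkylated in a reducing medium under forcing phase-transfer conditions, comes back to the route at 12.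

## Further compounds

F1 | step 5 | 2-(2,4-dimethoxyphenyl)-3-methoxy-6-(1,2,3-trimethoxy-4-oxocyclobut-2-en-1-yl)-4H-pyran-4-one (racemic) | COC1=C(OC)C(OC)(c2cc(=O)c(OC)c(-c3ccc(OC)cc3OC)o2)C1=O
F2 | step 5 | 2-(2,4-dimethoxyphenyl)-5-hydroxy-3,6,7,8-tetramethoxy-4H-chromen-4-one | COc1ccc(-c2oc3c(OC)c(OC)c(OC)c(O)c3c(=O)c2OC)c(OC)c1
F3 | step 4 | 2-(2,4-dimethoxyphenyl)-6-iodo-3-methoxy-4H-pyran-4-one | COc1ccc(-c2oc(I)cc(=O)c2OC)c(OC)c1
F4 | step 3 | 3-methoxy-4H-pyran-4-one | COc1coccc1=O
F5 | step 3 | chloro(3-methoxy-4-oxo-4H-pyran-2-yl)zinc | COc1c([Zn]Cl)occc1=O
F6 | step 3 | 1-iodo-2,4-dimethoxybenzene | COc1ccc(I)c(OC)c1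
F7 | step 6 | 2-(2,4-dimethoxyphenyl)-3,6,7-trimethoxy-4H-chromene-4,5,8-trione | COc1ccc(C2=C(OC)C(=O)C3=C(O2)C(=O)C(OC)=C(OC)C3=O)c(OC)c1
A1 | alternative 1 | 1-(2-hydroxy-3,4,5,6-tetramethoxyphenyl)ethan-1-one | CC(=O)c1c(O)c(OC)c(OC)c(OC)c1OC
A2 | alternative 1 | 2,4-dimethoxybenzaldehyde | COc1ccc(C=O)c(OC)c1
A3 | alternative 1 | (E)-3-(2,4-dimethoxyphenyl)-1-(2-hydroxy-3,4,5,6-tetramethoxyphenyl)prop-2-en-1-one | COc1ccc(/C=C/C(=O)c2c(O)c(OC)c(OC)c(OC)c2OC)c(OC)c1
A4 | alternative 1 | 2-(2,4-dimethoxyphenyl)-3-hydroxy-5,6,7,8-tetramethoxy-4H-chromen-4-one | COc1ccc(-c2oc3c(OC)c(OC)c(OC)c(OC)c3c(=O)c2O)c(OC)c1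
A5 | alternative 2 | 2-iodo-3,4,5,6-tetramethoxyphenol | COc1c(O)c(I)c(OC)c(OC)c1OC
A6 | alternative 2 | carbon monoxide | [C-]#[O+]
A7 | alternative 2 | 1-ethynyl-2,4-dimethoxybenzene | C#Cc1ccc(OC)cc1OC
A8 | alternative 2 | 2-(2,4-dimethoxyphenyl)-5,6,7,8-tetramethoxy-4H-chromen-4-one | COc1ccc(-c2cc(=O)c3c(OC)c(OC)c(OC)c(OC)c3o2)c(OC)c1
A9 | alternative 3 | 3,5,6,7,8-pentamethoxy-4H-chromen-4-one | COc1coc2c(OC)c(OC)c(OC)c(OC)c2c1=O
A10 | alternative 3 | 1,3-dimethoxybenzene | COc1cccc(OC)c1
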